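**Retrosynthetic overview**

1. Target numbering runs from C1 (benzylic CH2) to C22, with C3 the (S)-carbinol, C5 the ketone and C13=C14 the cis double bond. The last two steps only unmask: thioacetal hydrolysis at C5, then acidic loss of two methoxymethyl groups and one silyl group.
2. Key disconnection C14–C15: a Zweifel olefination unites an (E)-alkenyl pinacol boronate (C1–C14, all heteroatoms in place) with octyllithium made from 1-iodooctane. Two nucleophilic carbons (C–B and C–Li) are joined by oxidation with iodine through a 1,2-metallate shift, and the same operation inverts E to the required 13Z geometry.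
3. Enabling feature: the isolated C13=C14 bond has one hydrogen on each carbon, and C14 is bonded to C15, the unbranched primary carbon of a plain octyl chain. C14 can therefore carry boron (terminal alkyne, syn hydroboration) and C15 can be the migrating primary alkyl group. C5 is held as carbon 2 of a temporary 1,3-dithiane ring, which is inert to octyllithium.
4. C4–C5 and C5–C6 are made in one pot by a silyl-dithiane linchpin coupling (epoxide opening, 1,4-Brook rearrangement, alkylation), which also silylates O3. C13 and C14 come from acetylide, and C3 from an (S)-epoxide obtained by hydrolytic kinetic resolution.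
5. Rings: the arene is bought and no ring of the target is built. The oxirane (made in step 3) is opened in step 5, the dithiane ring enters in step 5 and leaves in step 9, and the dioxaborolane ring enters in step 7 and leaves in step 8.

Key step: step 8

**Route**

Step 1
Reactants: 1 4-bromobenzene-1,2-diol (4-bromocatechol)
Product: 2 4-bromo-1,2-bis(methoxymethoxy)benzene
Conditions: NaH, MOMCl, DMF, 0 °C → rt
Reagents that add atoms: chloromethyl methyl ether (MOMCl), COCCl
Why: Williamson-type O-alkylation of both phenoxides with the reactive chloromethyl ether should give the bis-acetal, which masks the catechol against the organometallic, basic and oxidising reagents used before the acidic last step.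

Step 2
Reactants: 2 4-bromo-1,2-bis(methoxymethoxy)benzene; 3 but-3-en-1-ylmagnesium bromide
Product: 4 4-(but-3-en-1-yl)-1,2-bis(methoxymethoxy)benzene
Conditions: PdCl2(dppf) (2 mol%), THF, rt → 50 °C
Reagents that add atoms: none
Why: Kumada coupling of an aryl bromide with a primary alkyl Grignard reagent is reliable with the wide-bite-angle dppf ligand on palladium, which favours reductive elimination over β-hydride elimination, and the terminal alkene and the acetals are inert.

Step 3
Reactants: 4 4-(but-3-en-1-yl)-1,2-bis(methoxymethoxy)benzene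
Product: 5 rac-2-{2-[3,4-bis(methoxymethoxy)phenyl]ethyl}oxirane
Conditions: mCPBA, NaHCO3, CH2Cl2, 0 °C → rt
Reagents that add atoms: 3-chloroperoxybenzoic acid (mCPBA), OOC(=O)c1cccc(Cl)c1
Why: Prilezhaev epoxidation of the isolated terminal alkene should proceed without attack on the buffered, acetal-protected arene, and the epoxide is formed as the racemate at this stage.

Step 4
Reactants: 5 rac-2-{2-[3,4-bis(methoxymethoxy)phenyl]ethyl}oxirane
Product: 6 (2S)-2-{2-[3,4-bis(methoxymethoxy)phenyl]ethyl}oxirane
Conditions: (S,S)-(salen)Co(OAc) (0.5 mol%), H2O (0.55 equiv), THF, 0 °C → rt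
Reagents that add atoms: none
Why: In the hydrolytic kinetic resolution the (S,S)-configured salen complex of trivalent cobalt hydrates the (R)-enantiomer of a 2-alkyloxirane much faster, so the (S)-epoxide should be recovered and sets C3 of the target under catalyst control (its configuration would be confirmed before the material is carried on).

Step 5
Reactants: 7 tert-butyl(1,3-dithian-2-yl)dimethylsilane; 6 (2S)-2-{2-[3,4-bis(methoxymethoxy)phenyl]ethyl}oxirane; 8 1-bromo-7-chloroheptane
Product: 12 tert-butyl({(2S)-4-[3,4-bis(methoxymethoxy)phenyl]-1-[2-(7-chloroheptyl)-1,3-dithian-2-yl]butan-2-yl}oxy)dimethylsilane, via lithiated silyl dithiane 9 (not isolated), via C-silyl lithium alkoxide 10 (not isolated), via O-silyl dithianyllithium 11 (not isolated)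
Conditions: 7, t-BuLi, Et2O, −78 → −45 °C; 6, −78 → −25 °C; then 8, HMPA/THF, −78 → 0 °C
Reagents that add atoms: none
Why: In this silyl-dithiane linchpin coupling (Corey–Seebach umpolung joined to an anion relay) the lithiated dithiane opens the epoxide at its unsubstituted carbon without touching C3, the polar additive triggers a 1,4-Brook rearrangement that silylates O3 and regenerates a dithianyl anion at C5, and this anion displaces bromide, not chloride, from 8.

Step 6
Reactants: 12 tert-butyl({(2S)-4-[3,4-bis(methoxymethoxy)phenyl]-1-[2-(7-chloroheptyl)-1,3-dithian-2-yl]butan-2-yl}oxy)dimethylsilane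
Product: 13 tert-butyl({(2S)-4-[3,4-bis(methoxymethoxy)phenyl]-1-[2-(non-8-yn-1-yl)-1,3-dithian-2-yl]butan-2-yl}oxy)dimethylsilane
Conditions: LiC≡CH·H2NCH2CH2NH2, NaI (cat.), DMSO/THF, rt
Reagents that add atoms: lithium acetylide–ethylenediamine complex, [Li]C#C.NCCN
Why: SN2 displacement of the primary chloride by acetylide in a dipolar aprotic solvent should install the terminal alkyne C13≡C14, and the fully substituted dithiane, the silyl ether and the acetals offer no site to the base.

Step 7
Reactants: 13 tert-butyl({(2S)-4-[3,4-bis(methoxymethoxy)phenyl]-1-[2-(non-8-yn-1-yl)-1,3-dithian-2-yl]butan-2-yl}oxy)dimethylsilane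
Product: 14 tert-butyl({(2S)-4-[3,4-bis(methoxymethoxy)phenyl]-1-{2-[(8E)-9-(4,4,5,5-tetramethyl-1,3,2-dioxaborolan-2-yl)non-8-en-1-yl]-1,3-dithian-2-yl}butan-2-yl}oxy)dimethylsilane
Conditions: pinacolborane, Cp2Zr(H)Cl (10 mol%), Et3N (10 mol%), THF, 60 °C
Reagents that add atoms: pinacolborane, CC1(C)OBOC1(C)C
Why: Zirconium-catalysed syn hydroboration of a terminal alkyne (hydrozirconation, then zirconium-to-boron exchange) places boron on the terminal carbon C14 and should give only the (E)-alkenyl boronic ester.

Step 8
Reactants: 14 the (E)-alkenyl pinacol boronate from step 7; 15 1-iodooctane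
Product: 19 tert-butyl({(2S)-4-[3,4-bis(methoxymethoxy)phenyl]-1-{2-[(8Z)-heptadec-8-en-1-yl]-1,3-dithian-2-yl}butan-2-yl}oxy)dimethylsilane, via octyllithium 16 (not isolated), via lithium boronate complex 17 (not isolated), via β-iodo boronic ester 18 (not isolated)
Conditions: 15 (1.3 equiv), t-BuLi (2.5 equiv), Et2O, −78 °C; add to 14, THF, −78 °C; I2 (1.2 equiv), THF, −78 °C; NaOMe, MeOH, −78 °C → rt
Reagents that add atoms: none
Why: Octyllithium 16, made by lithium–iodine exchange, should add to the vacant orbital on boron of 14 to give the tetracoordinate boronate 17; iodine then attacks the electron-rich C13=C14 bond and the octyl group shifts from boron to C14 anti to the iodonium bridge (1,2-metallate rearrangement) to give 18, from which attack of methoxide on boron triggers anti elimination of boron and iodide. The closest known reaction type is the Zweifel olefination of (E)-alkenyl pinacol boronates with primary alkyllithium reagents, which delivers (Z)-alkenes. No ring is closed and no lasting stereocentre is made: the transient centres C13 and C14 of 18 arise by anti addition and are erased by anti elimination, so the E geometry of 14 should be inverted stereospecifically to 13Z, while C3 is remote and untouched. The step needs octyllithium to choose boron and iodine to choose the boronate; the first is secured by holding C5 as carbon 2 of the 1,3-dithiane ring, which has no acidic hydrogen and no electrophilic site, and by the silyl and acetal ethers. The second is secured by the far higher nucleophilicity of the anionic alkenyl boronate over thioacetal sulfur and arene at −78 °C with a near-stoichiometric amount of I2. Only the octyl group can migrate, because the pinacol oxygens do not and no t-BuLi is left over, so a single constitution is expected.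

Step 9
Reactants: 19 tert-butyl({(2S)-4-[3,4-bis(methoxymethoxy)phenyl]-1-{2-[(8Z)-heptadec-8-en-1-yl]-1,3-dithian-2-yl}butan-2-yl}oxy)dimethylsilane
Product: 20 (3S,13Z)-1-[3,4-bis(methoxymethoxy)phenyl]-3-{[tert-butyl(dimethyl)silyl]oxy}docos-13-en-5-one
Conditions: MeI (excess), CaCO3, MeCN/H2O (9:1), 45 °C, dark
Reagents that add atoms: water, O
Why: Alkylative hydrolysis of the thioacetal (S-methylation, ring opening to a thionium ion, capture by water) under carbonate buffering should release the C5 ketone without an oxidant or a soft metal ion that could touch the Z-alkene or the electron-rich arene.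

Step 10
Reactants: 20 (3S,13Z)-1-[3,4-bis(methoxymethoxy)phenyl]-3-{[tert-butyl(dimethyl)silyl]oxy}docos-13-en-5-one
Product: 21 (3S,13Z)-1-(3,4-dihydroxyphenyl)-3-hydroxydocos-13-en-5-one
Conditions: HCl (1.25 M in MeOH), THF, 0 °C → rt, argon
Reagents that add atoms: none
Why: Acid-catalysed methanolysis should cleave both aryl methoxymethyl acetals and the secondary silyl ether in one operation at a temperature at which the β-hydroxy ketone should neither dehydrate nor undergo retro-aldol cleavage, and no base is present that would let air oxidise the catechol.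

**Compound list**

1 | 4-bromobenzene-1,2-diol | Oc1ccc(Br)cc1O | starting material
2 | 4-bromo-1,2-bis(methoxymethoxy)benzene | COCOc1ccc(Br)cc1OCOC | intermediate
3 | but-3-en-1-ylmagnesium bromide | C=CCC[Mg]Br | starting material
4 | 4-(but-3-en-1-yl)-1,2-bis(methoxymethoxy)benzene | C=CCCc1ccc(OCOC)c(OCOC)c1 | intermediate
5 | rac-2-{2-[3,4-bis(methoxymethoxy)phenyl]ethyl}oxirane | COCOc1ccc(CCC2CO2)cc1OCOC | intermediate
6 | (2S)-2-{2-[3,4-bis(methoxymethoxy)phenyl]ethyl}oxirane | COCOc1ccc(CC[C@H]2CO2)cc1OCOC | intermediate
7 | tert-butyl(1,3-dithian-2-yl)dimethylsilane | CC(C)(C)[Si](C)(C)C1SCCCS1 | starting material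
8 | 1-bromo-7-chloroheptane | ClCCCCCCCBr | starting material
9 | [2-(tert-butyldimethylsilyl)-1,3-dithian-2-yl]lithium | [Li]C1([Si](C)(C)C(C)(C)C)SCCCS1 | intermediate (not isolated)
10 | lithium (2S)-4-[3,4-bis(methoxymethoxy)phenyl]-1-[2-(tert-butyldimethylsilyl)-1,3-dithian-2-yl]butan-2-olate | CC(C)(C)[Si](C)(C)C1(SCCCS1)C[C@@H](O[Li])CCc1ccc(OCOC)c(OCOC)c1 | intermediate (not isolated)
11 | {2-[(2S)-4-[3,4-bis(methoxymethoxy)phenyl]-2-{[tert-butyl(dimethyl)silyl]oxy}butyl]-1,3-dithian-2-yl}lithium | [Li]C1(SCCCS1)C[C@@H](O[Si](C)(C)C(C)(C)C)CCc1ccc(OCOC)c(OCOC)c1 | intermediate (not isolated)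
12 | tert-butyl({(2S)-4-[3,4-bis(methoxymethoxy)phenyl]-1-[2-(7-chloroheptyl)-1,3-dithian-2-yl]butan-2-yl}oxy)dimethylsilane | ClCCCCCCCC1(SCCCS1)C[C@@H](O[Si](C)(C)C(C)(C)C)CCc1ccc(OCOC)c(OCOC)c1 | intermediate
13 | tert-butyl({(2S)-4-[3,4-bis(methoxymethoxy)phenyl]-1-[2-(non-8-yn-1-yl)-1,3-dithian-2-yl]butan-2-yl}oxy)dimethylsilane | C#CCCCCCCCC1(SCCCS1)C[C@@H](O[Si](C)(C)C(C)(C)C)CCc1ccc(OCOC)c(OCOC)c1 | intermediate
14 | tert-butyl({(2S)-4-[3,4-bis(methoxymethoxy)phenyl]-1-{2-[(8E)-9-(4,4,5,5-tetramethyl-1,3,2-dioxaborolan-2-yl)non-8-en-1-yl]-1,3-dithian-2-yl}butan-2-yl}oxy)dimethylsilane | CC1(C)OB(/C=C/CCCCCCCC2(SCCCS2)C[C@@H](O[Si](C)(C)C(C)(C)C)CCc2ccc(OCOC)c(OCOC)c2)OC1(C)C | intermediate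
15 | 1-iodooctane | CCCCCCCCI | starting material
16 | octyllithium | [Li]CCCCCCCC | intermediate (not isolated)
17 | lithium salt of the tetracoordinate borate from 14 (boron bears the octyl group, the (E)-alkenyl chain and the pinacol diolate) | [Li+].CCCCCCCC[B-]1(/C=C/CCCCCCCC2(SCCCS2)C[C@@H](O[Si](C)(C)C(C)(C)C)CCc2ccc(OCOC)c(OCOC)c2)OC(C)(C)C(C)(C)O1 | intermediate (not isolated)
18 | β-iodo pinacol boronate with boron and the octyl group on C14 and iodine on C13; the (3S,13S,14S) isomer is drawn, and its (3S,13R,14R) diastereomer from attack on the other alkene face is expected alongside and gives the same alkene | CCCCCCCC[C@H](B1OC(C)(C)C(C)(C)O1)[C@@H](I)CCCCCCCC2(SCCCS2)C[C@@H](O[Si](C)(C)C(C)(C)C)CCc2ccc(OCOC)c(OCOC)c2 | intermediate (not isolated)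
19 | tert-butyl({(2S)-4-[3,4-bis(methoxymethoxy)phenyl]-1-{2-[(8Z)-heptadec-8-en-1-yl]-1,3-dithian-2-yl}butan-2-yl}oxy)dimethylsilane | CCCCCCCC/C=C\CCCCCCCC1(SCCCS1)C[C@@H](O[Si](C)(C)C(C)(C)C)CCc1ccc(OCOC)c(OCOC)c1 | intermediate
20 | (3S,13Z)-1-[3,4-bis(methoxymethoxy)phenyl]-3-{[tert-butyl(dimethyl)silyl]oxy}docos-13-en-5-one | CCCCCCCC/C=C\CCCCCCCC(=O)C[C@@H](O[Si](C)(C)C(C)(C)C)CCc1ccc(OCOC)c(OCOC)c1 | intermediate
21 | (3S,13Z)-1-(3,4-dihydroxyphenyl)-3-hydroxydocos-13-en-5-one | CCCCCCCC/C=C\CCCCCCCC(=O)C[C@@H](O)CCc1ccc(O)c(O)c1 | target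

**Step count and risks**

Total step count: 10. Longest linear sequence: 10 steps (1 → 21); compounds 3, 7, 8 and 15 are bought and enter directly.

Steps most likely to fail:

1. Step 8 (key step). What may go wrong: incomplete formation of the boronate before iodine is added, or attack of iodine on thioacetal sulfur or on the electron-rich arene in competition with the boronate, either of which would lower conversion or erode the geometric purity of the alkene. The fallback sets out from 13 and 15 and comes back at 19, and makes the same C14–C15 bond at the alkyne oxidation level. Deprotonation of 13 with n-BuLi (THF, −78 °C) and alkylation of the lithium acetylide with 15 in THF/DMPU should give the internal alkyne tert-butyl({(2S)-4-[3,4-bis(methoxymethoxy)phenyl]-1-[2-(heptadec-8-yn-1-yl)-1,3-dithian-2-yl]butan-2-yl}oxy)dimethylsilane F1. Syn hydroboration with dicyclohexylborane (THF, 0 °C) should give the alkenylborane dicyclohexyl[(8Z)-1-{2-[(2S)-4-[3,4-bis(methoxymethoxy)phenyl]-2-{[tert-butyl(dimethyl)silyl]oxy}butyl]-1,3-dithian-2-yl}heptadec-8-en-9-yl]borane F2, whose C13-borylated regioisomer converges to the same product. Protonolysis of the C–B bond with acetic acid, which goes with retention, should then give 19. No transition metal is involved, so the sulfur cannot poison a catalyst.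

2. Step 5. What may go wrong: silyl migration that is incomplete or sets in too early, β-elimination of the silyloxide from the relayed anion, or slow alkylation of the hindered anion. The fallback sets out from 6 and comes back at 13: the dithiane is built first and coupled as a dianion. Commercial dec-9-yn-1-ol F3 is oxidised (PhI(OAc)2, TEMPO cat., CH2Cl2) to dec-9-ynal F4, which with propane-1,3-dithiol and BF3·OEt2 should give 2-(non-8-yn-1-yl)-1,3-dithiane F5. Two equivalents of n-BuLi (THF, −78 → −20 °C) should give [2-(9-lithionon-8-yn-1-yl)-1,3-dithian-2-yl]lithium F6. Only its dithianyl carbanion is nucleophilic enough to open 6 at the CH2 group (THF/DMPU, −78 → −20 °C), to give (2S)-4-[3,4-bis(methoxymethoxy)phenyl]-1-[2-(non-8-yn-1-yl)-1,3-dithian-2-yl]butan-2-ol F7. Silylation with TBSCl and imidazole in DMF then gives 13.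

3. Step 10. What may go wrong: acid-promoted dehydration of the β-hydroxy ketone to the conjugated enone, or oxidation of the freed catechol, while three protecting groups are removed. The fallback sets out from 19 and comes back at 21, and reverses the order of unmasking. Compound 19 is treated with HCl in MeOH/THF while C5 is still the thioacetal, which can neither dehydrate nor undergo retro-aldol cleavage, to give 4-[(3S)-4-{2-[(8Z)-heptadec-8-en-1-yl]-1,3-dithian-2-yl}-3-hydroxybutyl]benzene-1,2-diol F8. The dithiane is then opened last by alkylative hydrolysis (MeI, CaCO3, MeCN/H2O, 40 °C, argon), which is neutral and free of oxidant, to give 21.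

**Further compounds**

F1 | step 8 | tert-butyl({(2S)-4-[3,4-bis(methoxymethoxy)phenyl]-1-[2-(heptadec-8-yn-1-yl)-1,3-dithian-2-yl]butan-2-yl}oxy)dimethylsilane | CCCCCCCCC#CCCCCCCCC1(SCCCS1)C[C@@H](O[Si](C)(C)C(C)(C)C)CCc1ccc(OCOC)c(OCOC)c1
F2 | step 8 | dicyclohexyl[(8Z)-1-{2-[(2S)-4-[3,4-bis(methoxymethoxy)phenyl]-2-{[tert-butyl(dimethyl)silyl]oxy}butyl]-1,3-dithian-2-yl}heptadec-8-en-9-yl]borane | CCCCCCCC/C(B(C1CCCCC1)C1CCCCC1)=C\CCCCCCCC1(SCCCS1)C[C@@H](O[Si](C)(C)C(C)(C)C)CCc1ccc(OCOC)c(OCOC)c1
F3 | step 5 | dec-9-yn-1-ol | C#CCCCCCCCCO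
F4 | step 5 | dec-9-ynal | C#CCCCCCCCC=O
F5 | step 5 | 2-(non-8-yn-1-yl)-1,3-dithiane | C#CCCCCCCCC1SCCCS1
F6 | step 5 | [2-(9-lithionon-8-yn-1-yl)-1,3-dithian-2-yl]lithium | [Li]C#CCCCCCCCC1([Li])SCCCS1
F7 | step 5 | (2S)-4-[3,4-bis(methoxymethoxy)phenyl]-1-[2-(non-8-yn-1-yl)-1,3-dithian-2-yl]butan-2-ol | C#CCCCCCCCC1(SCCCS1)C[C@@H](O)CCc1ccc(OCOC)c(OCOC)c1
F8 | step 10 | 4-[(3S)-4-{2-[(8Z)-heptadec-8-en-1-yl]-1,3-dithian-2-yl}-3-hydroxybutyl]benzene-1,2-diol | CCCCCCCC/C=C\CCCCCCCC1(SCCCS1)C[C@@H](O)CCc1ccc(O)c(O)c1
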